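**Retrosynthetic overview**

1. Germacrane numbering is used: ring C1–C10, CH3 (C14) on C10, =CH2 (C15) on C4, lactone O–C6, C7–C11, C12=O, C11=C13H2. The target comes from Felkin-type reduction of the C5 ketone, which comes from Ni/Cr closure of the ten-membered ring at C4–C5 (vinyl triflate plus aldehyde).
2. The α-methylene lactone and the free C8–OH come from zinc-induced β-scission of a temporary 3-chlorotetrahydrofuran ring, O(on C8)–C13–C11–C7–C8. Both oxiranes come from a stereochemical relay that starts at (R)-but-3-yn-2-ol.
3. Key disconnection: the lactone O–C6 bond and the C11–C7 bond are made together by a Cu-catalysed chlorine-atom-transfer radical cyclisation/lactonisation of an open-chain 2,2-dichloro ester, ether-linked to a dienol.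
4. Enabling feature: the oxygen on C8 and the methylene carbon C13 of the γ-lactone ring both flank the C7–C11 bond. O–C13–C11–C7–C8 can therefore be closed as a five-membered ring that holds the C11 radical 5-exo to C7. The carbinol carbon C5 next to C6 can be carried as a diene carbon, which makes C6 allylic.
5. Ring order: tetrahydrofuran and γ-lactone together (step 4), then the C2–C3 oxirane, then the C1–C10 oxirane, then opening of the tetrahydrofuran, then the ten-membered carbocycle.

Key step: step 4

**Route**

Step 1
Reactants: 1 (2E,4E)-hexa-2,4-dienal; 2 allenylboronic acid pinacol ester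
Product: 4 (4S,5E,7E)-nona-5,7-dien-1-yn-4-ol, via borate ester 3 (not isolated)
Conditions: (S)-TRIP (5 mol %), 4 Å MS, toluene, −20 °C; aq. work-up
Reagents that add atoms: none
Why: The chiral-phosphoric-acid-catalysed asymmetric propargylation of an aldehyde with an allenylboronate (closed six-membered SE2′ transition state) should add only 1,2 to the dienal, and the catalyst enantiomer is chosen so that the C8 carbinol is formed S.

Step 2
Reactants: 4 (4S,5E,7E)-nona-5,7-dien-1-yn-4-ol
Product: 6 (1E,4S,5E,7E)-1-iodo-2-methylnona-1,5,7-trien-4-ol, via alkenylalane 5 (not isolated)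
Conditions: AlMe3, Cp2ZrCl2 (cat.), CH2Cl2, 0 °C to rt; then I2, THF, −30 °C
Reagents that add atoms: trimethylaluminium C[Al](C)C; iodine II
Why: The Negishi zirconium-catalysed carboalumination adds CH3 and Al syn and regioselectively to the terminal alkyne while the diene is inert, and iodinolysis with retention should give the E-trisubstituted iodoalkene (C14 on C10, iodine on C1).

Step 3
Reactants: 6 (1E,4S,5E,7E)-1-iodo-2-methylnona-1,5,7-trien-4-ol; 7 methyl 2-chloroacrylate
Product: 10 methyl 2,2-dichloro-3-{[(1E,4S,5E,7E)-1-iodo-2-methylnona-1,5,7-trien-4-yl]oxy}propanoate, via potassium alkoxide 8 (not isolated), via chloro enolate 9 (not isolated)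
Conditions: KHMDS, THF, −78 °C; then premixed 7 and C2Cl6, −78 °C
Reagents that add atoms: hexachloroethane ClC(Cl)(Cl)C(Cl)(Cl)Cl
Why: Proposed new method: the alkoxide 8 should add to the very electrophilic β-carbon of 7 (oxa-Michael), and the α-chloro ester enolate 9 should be chlorinated by hexachloroethane already present faster than it reverts or adds to a second acrylate, so that C13, C11 and C12 are attached to the C8 oxygen in one flask without touching C8; the closest known reaction types are the addition of alkoxides to 2-haloacrylates (the 2,3-dihalopropanoate/alkoxide route to 3-alkoxy-2-halopropanoates) and the chlorination of ester enolates with hexachloroethane.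

Step 4
Reactants: 10 methyl 2,2-dichloro-3-{[(1E,4S,5E,7E)-1-iodo-2-methylnona-1,5,7-trien-4-yl]oxy}propanoate
Product: 12 (3R,3aR,4S,6aR)-6a-chloro-4-[(E)-3-iodo-2-methylprop-2-enyl]-3-[(E)-prop-1-enyl]tetrahydro-1H,3H-furo[3,4-c]furan-1-one (cis-fused; both carbon side chains on the convex face; Cl cis to H-7), via allylic chloride 11 (not isolated)
Conditions: CuCl (10 mol %), tris(2-pyridylmethyl)amine (10 mol %), MeCN, degassed, 80 °C
Reagents that add atoms: none
Why: Cu(I) abstracts one chlorine of the dichloro ester to give the C11 radical, which closes the tetrahydrofuran by 5-exo-trig attack on C7 (the near diene terminus); the resulting allyl radical takes chlorine back from Cu(II) to give 11, and the ester carbonyl oxygen then displaces the allylic chloride at C6 (5-exo, SN2′ or allyl-cation capture) with loss of chloromethane, so that C11–C7 and O–C6 form in one redox-neutral operation. The closest known reaction types are the copper-catalysed atom-transfer radical cyclisation of ether-tethered 2,2-dichloro esters and the Kharasch addition–lactonisation of polychloro esters to α-chloro-γ-lactones. C7 is set by the C8 stereocentre through a chair-like transition state with the C9 side chain pseudo-equatorial, which places C6 and C9 trans on the new ring. C6 is set under product-development control, because the allylic chloride and the allylic lactone C–O bond ionise reversibly, so the propenyl group ends trans to C8 on the convex face of the cis-fused bicycle. C11 needs no control in the radical step, because its remaining C–Cl bond is homolysed reversibly by the catalyst, the epimers interconvert, and only the epimer with the ester cis to C6 can lactonise. The step needs attack on the diene rather than on the iodoalkene and 5-exo rather than 6-endo closure; the diene is nearer and gives a stabilised allyl radical, whereas the alternatives would be 6-exo or 7-endo closures onto a hindered trisubstituted alkene.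

Step 5
Reactants: 12 bicyclic chlorolactone vinyl iodide; 13 (R)-but-3-yn-2-ol
Product: 14 enynol: 12 with iodine replaced by a (3R)-3-hydroxybut-1-ynyl group (E alkene retained)
Conditions: PdCl2(PPh3)2 (cat.), CuI (cat.), Et3N, THF, rt
Reagents that add atoms: none
Why: In this Sonogashira coupling, oxidative addition to the vinyl iodide should be much faster than ionisation of the allylic lactone or attack on the tertiary C–Cl bond, and the alkene geometry and the carbinol configuration are retained.

Step 6
Reactants: 14 enynol
Product: 15 (1(10)E,2Z)-dienol: 14 with the alkyne reduced to the Z C2=C3 alkene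
Conditions: H2 (1 atm), Lindlar catalyst, quinoline, EtOAc, rt
Reagents that add atoms: none
Why: The Lindlar semihydrogenation delivers H2 syn to the adsorbed alkyne and should stop at the Z alkene, leaving the other alkenes and the C–Cl bond untouched.

Step 7
Reactants: 15 (E,Z)-dienol
Product: 16 cis-2,3-epoxy alcohol (C2 and C3 as in the target, carbinol C4 R, C1=C10 still an E alkene)
Conditions: Ti(OiPr)4 (cat.), t-BuOOH, 4 Å MS, CH2Cl2, −20 °C
Reagents that add atoms: tert-butyl hydroperoxide CC(C)(C)OO
Why: The metal-alkoxide-directed epoxidation of an allylic alcohol reaches only the alkene next to the carbinol, and 1,3-allylic strain in the Z alkene holds H-4 in the alkene plane, so oxygen is delivered from the hydroxyl-bearing face (threo) and sets C2 and C3.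

Step 8
Reactants: 16 epoxy alcohol
Product: 17 α,β-epoxy methyl ketone (C4=O, C15 as CH3)
Conditions: Dess–Martin periodinane, NaHCO3, CH2Cl2, 0 °C
Reagents that add atoms: none
Why: The Dess–Martin oxidation removes the relay stereocentre under neutral conditions, so no hydroxyl group can direct the next epoxidation to the wrong face.

Step 9
Reactants: 17 epoxy ketone
Product: 18 bis-epoxy ketone (C1, C10, C2, C3 as in the target)
Conditions: mCPBA (1 equiv), Na2HPO4, CH2Cl2, 0 °C
Reagents that add atoms: 3-chloroperbenzoic acid OOC(=O)c1cccc(Cl)c1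
Why: The Prilezhaev epoxidation should take the trisubstituted C1=C10 alkene before the acyloxy-deactivated propenyl group, and 1,3-allylic strain against C14 holds H-2 in the alkene plane, so the peracid attacks the face of the oxirane oxygen, away from C3 and its cis acetyl group, and sets C1 and C10.

Step 10
Reactants: 18 bis-epoxy ketone
Product: 20 vinyl triflate (C4(OTf)=C15H2), via potassium enolate 19 (not isolated)
Conditions: KHMDS (1 equiv), THF, −78 °C; then N-(5-chloro-2-pyridyl)bis(trifluoromethanesulfonimide)
Reagents that add atoms: N-(5-chloro-2-pyridyl)bis(trifluoromethanesulfonimide) O=S(=O)(N(c1ccc(Cl)cn1)S(=O)(=O)C(F)(F)F)C(F)(F)F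
Why: Kinetic enolate O-triflation should occur only at the methyl group, because the oxirane C–H is not enolisable and the quaternary chlorinated C11 leaves the lactone without an acidic proton.

Step 11
Reactants: 20 vinyl triflate
Product: 22 α-methylene-γ-lactone with free C8–OH (tetrahydrofuran opened), via zinc alkoxide 21 (not isolated)
Conditions: Zn–Cu couple, THF, ultrasound, rt; aq. NH4Cl
Reagents that add atoms: none
Why: In this Boord-type reductive β-elimination of a 3-halotetrahydrofuran, two-electron reduction of the carbonyl-activated C11–Cl bond in an aprotic medium should expel the C8 alkoxide from C13 and so create C11=C13 and free the C8 oxygen without affecting the oxiranes, the triflate or any stereocentre.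

Step 12
Reactants: 22 hydroxy α-methylene lactone; 23 angelic acid
Product: 25 C8 angelate, via mixed anhydride 24 (not isolated)
Conditions: 23, 2,4,6-trichlorobenzoyl chloride, Et3N, toluene, rt; then 22, 75 °C
Reagents that add atoms: none
Why: The Yamaguchi-type mixed-anhydride esterification without a nucleophilic catalyst should acylate the only hydroxyl group and keep the Z geometry of the angelate.

Step 13
Reactants: 25 angelate
Product: 26 aldehyde (C5HO on C6)
Conditions: OsO4 (cat.), NaIO4, 2,6-lutidine, dioxane–H2O, rt
Reagents that add atoms: osmium tetroxide O=[Os](=O)(=O)=O; sodium periodate [Na+].[O-]I(=O)(=O)=O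
Why: The Lemieux–Johnson cleavage should select the only non-conjugated, non-heteroatom-substituted alkene (the propenyl group) over the α-methylene lactone, the angelate and the vinyl triflate, and it unveils C5 without touching C6.

Step 14
Reactants: 26 aldehyde vinyl triflate
Product: 27 ten-membered allylic alcohol (C4=C15, C5–OH as epimer mixture)
Conditions: CrCl2 (excess), NiCl2 (cat.), DMSO–THF, syringe-pump high dilution, rt
Reagents that add atoms: none
Why: The Nozaki–Hiyama–Kishi macrocyclisation of a 2-triflyloxy-1-alkene onto an aldehyde forms C4–C5 and directly gives the exocyclic-methylene carbinol, tolerates esters, oxiranes and the α-methylene lactone, and need not control the C5 configuration at this stage.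

Step 15
Reactants: 27 macrocyclic allylic alcohol
Product: 28 macrocyclic C5 ketone (cross-conjugated with C4=C15)
Conditions: Dess–Martin periodinane, NaHCO3, CH2Cl2, 0 °C
Reagents that add atoms: none
Why: The Dess–Martin oxidation converges both C5 epimers to one enone under neutral conditions.

Step 16
Reactants: 28 macrocyclic ketone
Product: 29 target (EANPDB:COMP_00179)
Conditions: NaBH4, CeCl3·7H2O, MeOH, −78 °C
Reagents that add atoms: none
Why: The Luche 1,2-reduction should spare the α-methylene lactone and the angelate, and polar Felkin–Anh attack of hydride anti to the C6–O(lactone) bond should give the C5–OH syn to the C6 oxygen, which is the 5S configuration.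

**Compound list**

1 | (2E,4E)-hexa-2,4-dienal | C/C=C/C=C/C=O | starting material
2 | allenylboronic acid pinacol ester | C=C=CB1OC(C)(C)C(C)(C)O1 | starting material
3 | pinacol borate ester of 4 | C#CC[C@H](OB1OC(C)(C)C(C)(C)O1)/C=C/C=C/C | intermediate
4 | (4S,5E,7E)-nona-5,7-dien-1-yn-4-ol | C#CC[C@H](O)/C=C/C=C/C | intermediate
5 | (E)-alkenyl(dimethyl)alane, dimethylaluminium alkoxide | C[Al](C)/C=C(\C)C[C@H](O[Al](C)C)/C=C/C=C/C | intermediate
6 | (1E,4S,5E,7E)-1-iodo-2-methylnona-1,5,7-trien-4-ol | I/C=C(\C)C[C@H](O)/C=C/C=C/C | intermediate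
7 | methyl 2-chloroacrylate | C=C(Cl)C(=O)OC | starting material
8 | potassium alkoxide of 6 | I/C=C(\C)C[C@H]([O-])/C=C/C=C/C.[K+] | intermediate
9 | potassium α-chloro ester enolate | I/C=C(\C)C[C@H](OCC(Cl)=C([O-])OC)/C=C/C=C/C.[K+] | intermediate
10 | methyl 2,2-dichloro-3-(dienyloxy)propanoate (key-step precursor) | I/C=C(\C)C[C@H](OCC(Cl)(Cl)C(=O)OC)/C=C/C=C/C | intermediate
11 | 3-chlorotetrahydrofuran-3-carboxylate with 3-chlorobut-1-enyl group on C7 (C11 and CHCl epimers) | COC(=O)C1(Cl)CO[C@@H](C/C(C)=C/I)[C@@H]1/C=C/C(C)Cl | intermediate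
12 | (3R,3aR,4S,6aR)-6a-chloro-furo[3,4-c]furan-1-one with propenyl and iodomethallyl groups | O=C1O[C@H](/C=C/C)[C@@H]2[C@@]1(Cl)CO[C@H]2C/C(C)=C/I | intermediate
13 | (R)-but-3-yn-2-ol | C[C@@H](O)C#C | starting material
14 | enynol | O=C1O[C@H](/C=C/C)[C@@H]2[C@@]1(Cl)CO[C@H]2C/C(C)=C/C#C[C@@H](C)O | intermediate
15 | (E,Z)-dienol | O=C1O[C@H](/C=C/C)[C@@H]2[C@@]1(Cl)CO[C@H]2C/C(C)=C/C=C\[C@@H](C)O | intermediate
16 | cis-epoxy alcohol | O=C1O[C@H](/C=C/C)[C@@H]2[C@@]1(Cl)CO[C@H]2C/C(C)=C/[C@H]1O[C@H]1[C@@H](C)O | intermediate
17 | epoxy methyl ketone | O=C1O[C@H](/C=C/C)[C@@H]2[C@@]1(Cl)CO[C@H]2C/C(C)=C/[C@H]1O[C@H]1C(C)=O | intermediate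
18 | bis-epoxy methyl ketone | O=C1O[C@H](/C=C/C)[C@@H]2[C@@]1(Cl)CO[C@H]2C[C@@]1(C)O[C@@H]1[C@H]1O[C@H]1C(C)=O | intermediate
19 | potassium enolate of 18 | O=C1O[C@H](/C=C/C)[C@@H]2[C@@]1(Cl)CO[C@H]2C[C@@]1(C)O[C@@H]1[C@H]1O[C@H]1C(=C)[O-].[K+] | intermediate
20 | vinyl triflate | O=C1O[C@H](/C=C/C)[C@@H]2[C@@]1(Cl)CO[C@H]2C[C@@]1(C)O[C@@H]1[C@H]1O[C@H]1C(=C)OS(=O)(=O)C(F)(F)F | intermediate
21 | chlorozinc C8 alkoxide of 22 | C=C1C(=O)O[C@H](/C=C/C)[C@H]1[C@@H](O[Zn]Cl)C[C@@]1(C)O[C@@H]1[C@H]1O[C@H]1C(=C)OS(=O)(=O)C(F)(F)F | intermediate
22 | α-methylene lactone, C8–OH | C=C1C(=O)O[C@H](/C=C/C)[C@H]1[C@@H](O)C[C@@]1(C)O[C@@H]1[C@H]1O[C@H]1C(=C)OS(=O)(=O)C(F)(F)F | intermediate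
23 | angelic acid, (Z)-2-methylbut-2-enoic acid | C/C=C(/C)C(=O)O | starting material
24 | angelic 2,4,6-trichlorobenzoic anhydride | C/C=C(/C)C(=O)OC(=O)c1c(Cl)cc(Cl)cc1Cl | intermediate
25 | C8 angelate | C=C1C(=O)O[C@H](/C=C/C)[C@H]1[C@@H](OC(=O)/C(C)=C\C)C[C@@]1(C)O[C@@H]1[C@H]1O[C@H]1C(=C)OS(=O)(=O)C(F)(F)F | intermediate
26 | C5 aldehyde | C=C1C(=O)O[C@H](C=O)[C@H]1[C@@H](OC(=O)/C(C)=C\C)C[C@@]1(C)O[C@@H]1[C@H]1O[C@H]1C(=C)OS(=O)(=O)C(F)(F)F | intermediate
27 | ten-membered allylic alcohol, C5 epimers | C=C1C(=O)O[C@H]2[C@H]1[C@@H](OC(=O)/C(C)=C\C)C[C@@]1(C)O[C@@H]1[C@H]1O[C@H]1C(=C)C2O | intermediate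
28 | ten-membered C5 ketone | C=C1C(=O)O[C@H]2[C@H]1[C@@H](OC(=O)/C(C)=C\C)C[C@@]1(C)O[C@@H]1[C@H]1O[C@H]1C(=C)C2=O | intermediate
29 | EANPDB:COMP_00179 | C=C1C(=O)O[C@H]2[C@H]1[C@@H](OC(=O)/C(C)=C\C)C[C@@]1(C)O[C@@H]1[C@H]1O[C@H]1C(=C)[C@@H]2O | target

**Step count**

Total step count: 16. Longest linear sequence: 16 steps, from 1 to 29.

**Steps most likely to fail**

Step 3. The oxa-Michael addition may reverse, or the enolate may oligomerise the acrylate, before chlorination takes place. The fallback uses known chemistry, sets out from 6 and returns at 10. Compound 6 is converted with DMSO, Ac2O and AcOH into the methylthiomethyl ether F1. Sulfuryl chloride turns F1 into the chloromethyl ether F2. F2 is then alkylated with the Reformatsky reagent made from methyl trichloroacetate and zinc, which gives 10.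

Step 11. The zinc enolate may persist and be protonated on work-up instead of breaking the C13–O bond, because that bond lies inside a five-membered ring and overlaps poorly with the enolate. The fallback sets out from 20 and returns at 25. The chlorine is deliberately removed with zinc in aqueous NH4Cl–THF to give the C11–H lactone F3. F3 is deprotonated with KHMDS at −78 °C and warmed, so that the potassium enolate undergoes E1cB loss of the C8 alkoxide. The alkoxide is trapped in the same flask with the mixed anhydride 24 to give 25.

Step 14. Oligomerisation, epimerisation or reduction of the α-acyloxy aldehyde may outrun closure of the strained ten-membered ring. The fallback sets out from 25 and returns at 27. Fluoride-induced elimination of the triflate (TBAF) gives the terminal alkynyl oxirane F4. Lemieux–Johnson cleavage of F4 gives the ynal F5. A nickel(0)/bulky N-heterocyclic-carbene-catalysed reductive alkyne–aldehyde macrocyclisation with Et3SiH, in the exo-methylene mode, gives the C5 triethylsilyl ether F6. Buffered HF·pyridine then liberates 27.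

**Further compounds**

F1 | step 3 | methylthiomethyl ether of 6 | I/C=C(\C)C[C@H](OCSC)/C=C/C=C/C
F2 | step 3 | chloromethyl ether of 6 | I/C=C(\C)C[C@H](OCCl)/C=C/C=C/C
F3 | step 11 | dechlorinated (C11–H) cis-fused lactone vinyl triflate | O=C1O[C@H](/C=C/C)[C@@H]2[C@H]1CO[C@H]2C[C@@]1(C)O[C@@H]1[C@H]1O[C@H]1C(=C)OS(=O)(=O)C(F)(F)F
F4 | step 14 | terminal alkynyl bis-epoxide angelate | C=C1C(=O)O[C@H](/C=C/C)[C@H]1[C@@H](OC(=O)/C(C)=C\C)C[C@@]1(C)O[C@@H]1[C@H]1O[C@H]1C#C
F5 | step 14 | ynal | C=C1C(=O)O[C@H](C=O)[C@H]1[C@@H](OC(=O)/C(C)=C\C)C[C@@]1(C)O[C@@H]1[C@H]1O[C@H]1C#C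
F6 | step 14 | macrocyclic C5 triethylsilyl ether (C5 epimers) | C=C1C(=O)O[C@H]2[C@H]1[C@@H](OC(=O)/C(C)=C\C)C[C@@]1(C)O[C@@H]1[C@H]1O[C@H]1C(=C)C2O[Si](CC)(CC)CC
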